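Leoligin's tetrahydrofuran (O1, C2–C5) contains the three-atom unit C2(aryl)–O1–C5H2, and its cis arms C9 (on C3) and C7′ (on C4) can be tied back as the carbonyl and acetal carbons of a cis-fused γ-lactone. The ring is therefore cut at C2–C3 and C4–C5: a (3+2) cycloaddition of the carbonyl ylide ArCH=O(+)–CH2(−) onto the C=C of (5S)-5-(d-menthyloxy)furan-2(5H)-one forms both bonds, the ring and the C2, C3 and C4 stereocentres at once. The ylide precursor is the α-chloro-3,4-dimethoxybenzyl (trimethylsilyl)methyl ether, unmasked by fluoride. Aryl Grignard addition, benzylic hydrogenolysis, reduction and angeloylation finish the synthesis.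

Key step: step 5

Remark (numbering): target atoms are O1, C2 (aryl), C3 (bearing C9H2O), C4 (bearing C7′H2Ar), C5; bicyclic lactones are numbered as furo[3,4-c]furan-1-ones (C1 carbonyl, O2, C3, C3a, C4, O5, C6, C6a).
Remark (structure): with this numbering the cycloadduct carries its aryl group at C6, next to the carbonyl-bearing ring-fusion carbon C6a, not at C4; the 6-aryl-3-menthyloxy regioisomer is the one the route needs and is used below.
Remark (precursor): the α-chloro ether of this electron-rich aldehyde ionises too easily to be purified or stored; it is drawn fresh from a stable bis(silylmethyl) acetal and used crude, in excess over the chiral butenolide.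
Assumption: 3,4-dimethoxyphenylmagnesium bromide (THF solution) and angelic acid are purchased.

Step 1
Reactants: 1 furfural
Product: 2 5-hydroxyfuran-2(5H)-one (racemic)
Conditions: O2, hν (visible), rose bengal (cat.), MeOH, rt
Reagents that add atoms: dioxygen, O=O
Why: Dye-sensitised singlet-oxygen [4+2] photooxygenation across the furan 2,5-positions, followed by methanolysis that expels the formyl carbon as methyl formate, should leave the γ-hydroxybutenolide; its hemiacetal carbon is racemic and is fixed in step 2.

Step 2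
Reactants: 2 5-hydroxyfuran-2(5H)-one; 3 (+)-menthol [(1S,2R,5S)-2-isopropyl-5-methylcyclohexanol]
Product: 4 (5S)-5-(d-menthyloxy)furan-2(5H)-one [(5S)-5-{[(1S,2R,5S)-2-isopropyl-5-methylcyclohexyl]oxy}furan-2(5H)-one]
Conditions: CSA (cat.), toluene, reflux, Dean–Stark; crystallisation from petroleum ether (−20 °C), mother liquor re-equilibrated (CSA) and recrystallised
Reagents that add atoms: none
Why: Acid-catalysed acetalisation of the pseudo-acid gives both C5 epimers, which interconvert under acid while the 5S epimer, the enantiomer of the readily crystallising (5R)-l-menthyloxy compound, should crystallise out, so the acetal stereocentre is set by crystallisation-induced diastereomer transformation.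

Step 3
Reactants: 5 veratraldehyde; 6 (trimethylsilyl)methanol
Product: 8 4-{bis[(trimethylsilyl)methoxy]methyl}-1,2-dimethoxybenzene, via veratraldehyde dimethyl acetal 7 (not isolated)
Conditions: HC(OMe)3 (1.2 equiv), p-TsOH (1 mol %), MeOH, rt; evaporate; 6 (3 equiv), toluene, 100 °C with distillation of MeOH; Et3N quench
Reagents that add atoms: none
Why: Orthoformate-driven acetalisation followed by acid-catalysed transacetalisation, pulled to the bis(silylmethyl) acetal by removing the lower-boiling methanol, is ordinary acetal exchange and creates no stereocentre.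

Step 4
Reactants: 8 4-{bis[(trimethylsilyl)methoxy]methyl}-1,2-dimethoxybenzene
Product: 9 {[chloro(3,4-dimethoxyphenyl)methoxy]methyl}trimethylsilane (racemic α-chloro ether)
Conditions: AcCl (1.1 equiv), SOCl2 (2 mol %), CH2Cl2, 0 °C → rt; volatiles and Me3SiCH2OAc removed at 0.1 mbar; used at once
Reagents that add atoms: acetyl chloride, CC(Cl)=O
Why: Cleavage of a benzaldehyde acetal by an acyl chloride (O-acylation, loss of the ester, chloride capture of the aryl-stabilised oxocarbenium ion) is the classical route to α-chlorobenzyl ethers; the chloro carbon is racemic and becomes planar in step 5.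

Step 5
Reactants: 9 {[chloro(3,4-dimethoxyphenyl)methoxy]methyl}trimethylsilane; 4 (5S)-5-(d-menthyloxy)furan-2(5H)-one
Product: 11 (3S,3aR,6S,6aS)-6-(3,4-dimethoxyphenyl)-3-[(1S,2R,5S)-menthyloxy]tetrahydro-1H-furo[3,4-c]furan-1-one, via carbonyl ylide 10 (not isolated)
Conditions: CsF (3 equiv, dried), MeCN, rt; 9 (2 equiv) added over 4 h to 4 and CsF
Reagents that add atoms: none
Why: Fluoride attacks silicon and chloride leaves (the electron-rich aryl group lets 9 ionise to a silylmethyl oxocarbenium ion first), which frees the four-electron dipole 10; this should add to the electron-poor C=C of 4 in one concerted suprafacial [π4s+π2s] event that forms C6–C6a and C3a–C4 (target C2–C3 and C4–C5). The closest known chemistry is the cycloaddition of non-stabilised carbonyl ylides, generated by silicon-based 1,3-elimination from α-halo α′-silyl ethers, to acrylate-type alkenes, together with the anti-selective dipolar cycloadditions of 5-menthyloxyfuran-2(5H)-one. The tetrahydrofuran ring closes by intermolecular (3+2) annulation across an endocyclic cis alkene, both C–C bonds on the same face, so it can only be cis-fused and C9 and C7′ end up cis. C3a and C6a (target C4 and C3) are set by addition to the face opposite the menthyloxy group at C3, the one stereocentre of 4, and C6 (target C2) by an exo transition state of the E-ylide that leaves the aryl group on the convex face, trans to the lactone carbonyl carbon. The step needs one regiochemistry: the dimethoxyphenyl group holds the positive charge at its own carbon, so the larger HOMO coefficient lies on the CH2 terminus, which should bond to the β-carbon (largest LUMO coefficient), while the bulky ArCH end stays away from the acetal. Slow addition of an excess of 9 keeps the ylide dilute so that capture by 4 can outrun its self-reaction.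

Step 6
Reactants: 11 (3S,3aR,6S,6aS)-6-(3,4-dimethoxyphenyl)-3-[(1S,2R,5S)-menthyloxy]tetrahydro-1H-furo[3,4-c]furan-1-one
Product: 12 (3aR,6S,6aS)-6-(3,4-dimethoxyphenyl)-3-hydroxytetrahydro-1H-furo[3,4-c]furan-1-one (lactol; both C3 epimers)
Conditions: 2 M aq. HCl, 1,4-dioxane, 60 °C
Reagents that add atoms: water, O
Why: Acid-catalysed hydrolysis of the acylal-type menthyl acetal should release (+)-menthol and give the cyclic pseudo-acid, whose closed lactol form keeps the carbon α to the masked aldehyde (C3a) locked cis, while dilute aqueous acid should leave the benzylic ring ether intact.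

Step 7
Reactants: 12 (3aR,6S,6aS)-6-(3,4-dimethoxyphenyl)-3-hydroxytetrahydro-1H-furo[3,4-c]furan-1-one; 13 3,4-dimethoxyphenylmagnesium bromide
Product: 15 (3aR,6S,6aS)-3,6-bis(3,4-dimethoxyphenyl)tetrahydro-1H-furo[3,4-c]furan-1-one (C3 epimers), via hydroxy acid 14 (not isolated)
Conditions: 13 (3 equiv, 0.5 M in THF), THF, −78 → 0 °C; then 2 M HCl, rt
Reagents that add atoms: none
Why: The first equivalent of Grignard reagent deprotonates the lactol and opens it to the aldehyde carboxylate, the second adds to the aldehyde (Grignard addition to a pseudo-acid), and on acidification the cis-disposed carbinol and carboxyl groups of 14 should close to the γ-lactone; the new C3 (C7′) centre may form as a mixture because step 8 removes it.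

Step 8
Reactants: 15 (3aR,6S,6aS)-3,6-bis(3,4-dimethoxyphenyl)tetrahydro-1H-furo[3,4-c]furan-1-one
Product: 16 (2S,3S,4R)-4-(3,4-dimethoxybenzyl)-2-(3,4-dimethoxyphenyl)tetrahydrofuran-3-carboxylic acid
Conditions: H2 (1 atm), 10% Pd/C, Et3N (1.1 equiv), EtOAc–EtOH, rt; stopped when 15 is consumed; dilute acid work-up
Reagents that add atoms: none
Why: Palladium-catalysed benzylic hydrogenolysis is much easier for the acyloxy (lactone) C7′–O bond than for the alkyl ether bond at C6, and the amine, which keeps the medium from turning acidic, should further suppress cleavage of the ring ether, so only the lactone C–O bond is cut and no ring stereocentre is touched.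

Step 9
Reactants: 16 (2S,3S,4R)-4-(3,4-dimethoxybenzyl)-2-(3,4-dimethoxyphenyl)tetrahydrofuran-3-carboxylic acid
Product: 17 [(2S,3R,4R)-4-(3,4-dimethoxybenzyl)-2-(3,4-dimethoxyphenyl)tetrahydrofuran-3-yl]methanol
Conditions: BH3·THF (2.5 equiv), THF, 0 °C → rt; MeOH, then aq. NaHCO3
Reagents that add atoms: none
Why: Borane reduces carboxylic acids chemoselectively through acyloxyboranes without enolisation, so C3 should keep its configuration (its descriptor changes from S to R only through CIP priorities).

Step 10
Reactants: 17 [(2S,3R,4R)-4-(3,4-dimethoxybenzyl)-2-(3,4-dimethoxyphenyl)tetrahydrofuran-3-yl]methanol; 18 angelic acid [(2Z)-2-methylbut-2-enoic acid]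
Product: 19 leoligin
Conditions: 18 (1.5 equiv), PPh3 (1.5 equiv), DIAD (1.5 equiv), THF, 0 °C → rt
Reagents that add atoms: none
Why: In the Mitsunobu esterification the carboxylate acts only as a nucleophile toward the alkoxyphosphonium salt of the primary alcohol, so the acyl group is never activated and the Z double bond should not isomerise to the tiglate; displacement occurs at the achiral C9H2 and leaves the three ring stereocentres alone.

Compound list
1 | furfural | O=Cc1ccco1 | starting material
2 | 5-hydroxyfuran-2(5H)-one (racemic) | O=C1C=CC(O)O1 | intermediate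
3 | (+)-menthol, (1S,2R,5S)-2-isopropyl-5-methylcyclohexanol | C[C@H]1CC[C@@H]([C@H](C1)O)C(C)C | starting material
4 | (5S)-5-(d-menthyloxy)furan-2(5H)-one | O=C1O[C@H](O[C@H]2C[C@@H](C)CC[C@@H]2C(C)C)C=C1 | intermediate
5 | veratraldehyde (3,4-dimethoxybenzaldehyde) | COc1ccc(C=O)cc1OC | starting material
6 | (trimethylsilyl)methanol | C[Si](C)(C)CO | starting material
7 | veratraldehyde dimethyl acetal, 4-(dimethoxymethyl)-1,2-dimethoxybenzene | COc1ccc(C(OC)OC)cc1OC | intermediate
8 | 4-{bis[(trimethylsilyl)methoxy]methyl}-1,2-dimethoxybenzene | COc1ccc(C(OC[Si](C)(C)C)OC[Si](C)(C)C)cc1OC | intermediate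
9 | {[chloro(3,4-dimethoxyphenyl)methoxy]methyl}trimethylsilane (racemic) | COc1ccc(C(Cl)OC[Si](C)(C)C)cc1OC | intermediate
10 | carbonyl ylide, (3,4-dimethoxybenzylidene)(methylide)oxonium | COc1ccc(C=[O+][CH2-])cc1OC | intermediate
11 | (3S,3aR,6S,6aS)-6-(3,4-dimethoxyphenyl)-3-[(1S,2R,5S)-menthyloxy]tetrahydro-1H-furo[3,4-c]furan-1-one (cis-fused; aryl exo) | O=C1O[C@H](O[C@H]3C[C@@H](C)CC[C@@H]3C(C)C)[C@H]2CO[C@H](c4ccc(OC)c(OC)c4)[C@@H]12 | intermediate
12 | (3aR,6S,6aS)-6-(3,4-dimethoxyphenyl)-3-hydroxytetrahydro-1H-furo[3,4-c]furan-1-one (C3 epimers) | O=C1OC(O)[C@H]2CO[C@H](c3ccc(OC)c(OC)c3)[C@@H]12 | intermediate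
13 | 3,4-dimethoxyphenylmagnesium bromide | COc1ccc([Mg]Br)cc1OC | starting material
14 | (2S,3S,4R)-2-(3,4-dimethoxyphenyl)-4-[(3,4-dimethoxyphenyl)(hydroxy)methyl]tetrahydrofuran-3-carboxylic acid (carbinol epimers) | OC(=O)[C@H]1[C@@H](C(O)c2ccc(OC)c(OC)c2)CO[C@@H]1c1ccc(OC)c(OC)c1 | intermediate
15 | (3aR,6S,6aS)-3,6-bis(3,4-dimethoxyphenyl)tetrahydro-1H-furo[3,4-c]furan-1-one (C3 epimers) | O=C1OC(c3ccc(OC)c(OC)c3)[C@H]2CO[C@H](c4ccc(OC)c(OC)c4)[C@@H]12 | intermediate
16 | (2S,3S,4R)-4-(3,4-dimethoxybenzyl)-2-(3,4-dimethoxyphenyl)tetrahydrofuran-3-carboxylic acid | OC(=O)[C@H]1[C@@H](Cc2ccc(OC)c(OC)c2)CO[C@@H]1c1ccc(OC)c(OC)c1 | intermediate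
17 | [(2S,3R,4R)-4-(3,4-dimethoxybenzyl)-2-(3,4-dimethoxyphenyl)tetrahydrofuran-3-yl]methanol | OC[C@H]1[C@@H](Cc2ccc(OC)c(OC)c2)CO[C@@H]1c1ccc(OC)c(OC)c1 | intermediate
18 | angelic acid, (2Z)-2-methylbut-2-enoic acid | C/C=C(/C)C(=O)O | starting material
19 | leoligin, [(2S,3R,4R)-4-(3,4-dimethoxybenzyl)-2-(3,4-dimethoxyphenyl)tetrahydrofuran-3-yl]methyl (2Z)-2-methylbut-2-enoate | C/C=C(/C)C(=O)OC[C@H]1[C@@H](Cc2ccc(OC)c(OC)c2)CO[C@@H]1c1ccc(OC)c(OC)c1 | target

Total step count: 10
Longest linear sequence: 8 steps (1, 2, 5–10; the branch 3, 4, 5–10 is equally long)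

Steps most likely to fail

1. Step 5. The ylide may be consumed by self-reaction or protonation before the moderately reactive butenolide traps it, or the dipole may add in the opposite orientation or with the aryl group endo, so that regio- or exo-selectivity is lost. Fallback (sets out from 5, returns at 17), built on radical cyclisation and cross-coupling:
- Veratraldehyde 5 would be vinylated (CH2=CHMgBr, THF, 0 °C) to racemic 1-(3,4-dimethoxyphenyl)prop-2-en-1-ol F1.
- Lipase-catalysed acetylation (Burkholderia cepacia lipase, vinyl acetate, MTBE) should leave the (S)-alcohol F2 and turn its antipode into the (R)-acetate F3, which is removed by chromatography.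
- O-Alkylation (NaH, propargyl bromide, THF) gives the propargyl ether F4, and epoxidation of its vinyl group (mCPBA, CH2Cl2) the epoxide F5.
- Cp2TiCl (from Cp2TiCl2 and Zn, THF) opens the epoxide to a β-titanoxy radical that cyclises 5-exo-dig onto the alkyne, trans to the aryl group, giving the methylidene-tetrahydrofuran alcohol F6.
- 9-BBN should add from the face opposite the hydroxymethyl group to give the alkylborane F7, which is coupled in the same flask with 4-bromo-1,2-dimethoxybenzene (Pd(dppf)Cl2, aq. NaOH, THF, 60 °C; B-alkyl Suzuki–Miyaura coupling) to give 17.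

This path sets C2 by resolution, C3 in the radical cyclisation and C4 in the hydroboration, and needs neither ylide nor butenolide.

2. Step 8. Over-reduction may occur, with the catalyst also cleaving the benzylic ring ether C6–O5 (target C2–O1), or the amine-buffered catalyst may fail to cut the lactone at a useful rate. Fallback (sets out from 15, returns at 17), replacing hydrogenolysis by radical deoxygenation:
- LiAlH4 (THF, 0 °C, basic work-up) reduces 15 to the diol F8.
- TBSCl and imidazole (CH2Cl2, 0 °C) silylate only the primary hydroxyl to give the silyl ether F9.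
- 1,1′-Thiocarbonyldiimidazole (DMAP, CH2Cl2, rt) converts the benzylic hydroxyl into the imidazole-1-carbothioate F10.
- Bu3SnH and AIBN (toluene, 90 °C; Barton–McCombie deoxygenation) replace it by hydrogen to give the silyl ether F11; this radical C–O cleavage cannot touch the ring ether.
- TBAF (THF) then frees 17.

3. Step 7. The basic Grignard reagent may enolise the ring-opened aldehyde carboxylate, which would epimerise target C4, or the lactol may open incompletely. Fallback (sets out from 11, returns at 15), replacing nucleophilic by electrophilic arylation: the menthyl acetal 11 is ionised with BF3·OEt2 (CH2Cl2, −40 → 0 °C) in the presence of 1,2-dimethoxybenzene (5 equiv). The acyloxy-carbenium ion should alkylate the arene para to a methoxy group (Friedel–Crafts reaction of a pseudo-ester), giving 15 directly while the masked aldehyde never leaves its cis-fused ring. No compound outside the list is made (F0).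

Further compounds
F1 | step 5 | rac-1-(3,4-dimethoxyphenyl)prop-2-en-1-ol | C=CC(O)c1ccc(OC)c(OC)c1
F2 | step 5 | (1S)-1-(3,4-dimethoxyphenyl)prop-2-en-1-ol | C=C[C@H](O)c1ccc(OC)c(OC)c1
F3 | step 5 | (1R)-1-(3,4-dimethoxyphenyl)prop-2-en-1-yl acetate | C=C[C@@H](OC(C)=O)c1ccc(OC)c(OC)c1
F4 | step 5 | 1,2-dimethoxy-4-[(1S)-1-(prop-2-yn-1-yloxy)prop-2-en-1-yl]benzene | C=C[C@H](OCC#C)c1ccc(OC)c(OC)c1
F5 | step 5 | 2-[(R)-(3,4-dimethoxyphenyl)(prop-2-yn-1-yloxy)methyl]oxirane (epoxide carbon as a mixture) | C1OC1[C@H](OCC#C)c1ccc(OC)c(OC)c1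
F6 | step 5 | [(2S,3R)-2-(3,4-dimethoxyphenyl)-4-methylidenetetrahydrofuran-3-yl]methanol | OC[C@H]1C(=C)CO[C@@H]1c1ccc(OC)c(OC)c1
F7 | step 5 | [(2S,3R,4R)-4-(9-borabicyclo[3.3.1]nonan-9-ylmethyl)-2-(3,4-dimethoxyphenyl)tetrahydrofuran-3-yl]methanol | OC[C@H]1[C@@H](CB2C3CCCC2CCC3)CO[C@@H]1c1ccc(OC)c(OC)c1
F8 | step 8 | [(2S,3R,4R)-2-(3,4-dimethoxyphenyl)-4-[(3,4-dimethoxyphenyl)(hydroxy)methyl]tetrahydrofuran-3-yl]methanol (carbinol epimers) | OC[C@H]1[C@@H](C(O)c2ccc(OC)c(OC)c2)CO[C@@H]1c1ccc(OC)c(OC)c1
F9 | step 8 | [(3R,4R,5S)-4-({[tert-butyl(dimethyl)silyl]oxy}methyl)-5-(3,4-dimethoxyphenyl)tetrahydrofuran-3-yl](3,4-dimethoxyphenyl)methanol (carbinol epimers) | CC(C)(C)[Si](C)(C)OC[C@H]1[C@@H](C(O)c2ccc(OC)c(OC)c2)CO[C@@H]1c1ccc(OC)c(OC)c1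
F10 | step 8 | O-{[(3R,4R,5S)-4-({[tert-butyl(dimethyl)silyl]oxy}methyl)-5-(3,4-dimethoxyphenyl)tetrahydrofuran-3-yl](3,4-dimethoxyphenyl)methyl} 1H-imidazole-1-carbothioate | CC(C)(C)[Si](C)(C)OC[C@H]1[C@@H](C(OC(=S)n3ccnc3)c2ccc(OC)c(OC)c2)CO[C@@H]1c1ccc(OC)c(OC)c1
F11 | step 8 | tert-butyl{[(2S,3R,4R)-4-(3,4-dimethoxybenzyl)-2-(3,4-dimethoxyphenyl)tetrahydrofuran-3-yl]methoxy}dimethylsilane | CC(C)(C)[Si](C)(C)OC[C@H]1[C@@H](Cc2ccc(OC)c(OC)c2)CO[C@@H]1c1ccc(OC)c(OC)c1
F0 | step 7 | none | none
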